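**Retrosynthetic overview**

- The strategy rests on the ring pattern C1(=O)–C6H=C5(OMe): C1 and C5 are 1,3-related through C6, so the dienone is the methyl enol ether of a 4,4-disubstituted cyclohex-5-ene-1,3-dione. Removing the O-methyl group and then the C6–C1 bond leaves a C5 methyl ketone and a Z enoate (C1–C2=C3), both on the quaternary C4.
- The C2=C3 Z enoate with its allyl group comes from a Still–Gennari olefination of a C3 aldehyde that already carries C4(OMe)(COCH3).
- C4 and C8 are set together on an open chain by asymmetric epoxidation of a trisubstituted allylic alcohol and Me3Al opening at C8. The two CH2O arms on C4 then become the acetyl group (C5/C6) and the formyl group (C3).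
- The allylic alcohol comes from eugenol (as its TIPS ether) by cross-metathesis with a 2-(benzyloxymethyl)acrylate and ester reduction.
- Only one ring is formed, the dienone ring, in the key step; enol ether formation and desilylation finish the synthesis.

Key step: step 14

Assumption: the Ti/L-(+)-tartrate epoxidation of 7 is taken to show the facial sense established for (E)-2-methylalk-2-en-1-ols, which give (2S,3S)-epoxy alcohols; the quaternary carbon of 8 reads R only because CH2OBn outranks CH2OH.

**Route**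

Step 1
Reactants: 1 eugenol
Product: 2 4-allyl-2-methoxy-1-(triisopropylsilyloxy)benzene
Conditions: TIPSCl, imidazole, DMF, rt
Reagents that add atoms: triisopropylsilyl chloride, CC(C)[Si](Cl)(C(C)C)C(C)C
Why: Silylation of the phenol gives an aryl TIPS ether that should survive hydride, organoaluminium, Grignard, alkoxide and amide bases and is removed at the end by fluoride.

Step 2
Reactants: 3 methyl 2-(bromomethyl)acrylate; 4 benzyl alcohol
Product: 5 methyl 2-[(benzyloxy)methyl]prop-2-enoate
Conditions: Et3N, CH2Cl2, 0 °C to rt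
Reagents that add atoms: none
Why: Amine-mediated allylic substitution (SN2′ by the amine, then SN2′ by the alcohol) of a 2-(bromomethyl)acrylate returns the ether with the acrylate unit intact.

Step 3
Reactants: 2 4-allyl-2-methoxy-1-(triisopropylsilyloxy)benzene; 5 methyl 2-[(benzyloxy)methyl]prop-2-enoate
Product: 6 methyl (E)-2-[(benzyloxy)methyl]-4-[3-methoxy-4-(triisopropylsilyloxy)phenyl]but-2-enoate
Conditions: Hoveyda–Grubbs II (5 mol %), 1,4-benzoquinone (10 mol %), 5 (3 equiv), CH2Cl2, 40 °C
Reagents that add atoms: none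
Why: Olefin cross-metathesis of a terminal alkene with a 1,1-disubstituted acrylate (as with methacrylates and itaconates) should give the trisubstituted enoate with the ester trans to the arylmethyl group under thermodynamic control, benzoquinone suppressing migration of the allylarene double bond.

Step 4
Reactants: 6 methyl (E)-2-[(benzyloxy)methyl]-4-[3-methoxy-4-(triisopropylsilyloxy)phenyl]but-2-enoate
Product: 7 (Z)-2-[(benzyloxy)methyl]-4-[3-methoxy-4-(triisopropylsilyloxy)phenyl]but-2-en-1-ol (CH2OH trans to the arylmethyl group)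
Conditions: DIBAL-H (2.5 equiv), CH2Cl2, −78 °C; Rochelle salt
Reagents that add atoms: none
Why: DIBAL reduction of an α,β-unsaturated ester stops cleanly at the allylic alcohol without touching the alkene geometry, the benzyl ether or the silyl ether.

Step 5
Reactants: 7 (Z)-2-[(benzyloxy)methyl]-4-[3-methoxy-4-(triisopropylsilyloxy)phenyl]but-2-en-1-ol
Product: 8 [(2R,3S)-2-[(benzyloxy)methyl]-3-[3-methoxy-4-(triisopropylsilyloxy)benzyl]oxiran-2-yl]methanol
Conditions: Ti(OiPr)4 (10 mol %), L-(+)-diethyl tartrate (12 mol %), t-BuOOH, 4 Å MS, CH2Cl2, −20 °C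
Reagents that add atoms: tert-butyl hydroperoxide, CC(C)(C)OO
Why: Sharpless asymmetric epoxidation of a primary allylic alcohol with a 3-substituent trans to CH2OH (the best substrate class): the titanium tartrate binds the CH2OH group and delivers oxygen to one face of the alkene, so C4 and C8 are set together under reagent control.

Step 6
Reactants: 8 [(2R,3S)-2-[(benzyloxy)methyl]-3-[3-methoxy-4-(triisopropylsilyloxy)benzyl]oxiran-2-yl]methanol
Product: 9 (2R,3R)-2-[(benzyloxy)methyl]-4-[3-methoxy-4-(triisopropylsilyloxy)phenyl]-3-methylbutane-1,2-diol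
Conditions: Me3Al (3 equiv), hexane/CH2Cl2, 0 °C to rt
Reagents that add atoms: trimethylaluminium, C[Al](C)C
Why: Trimethylaluminium opening of a 2,3-epoxy alcohol: the aluminium alkoxide of the CH2OH group activates the epoxide and methyl is transferred to the distal secondary carbon C8 (C4 is fully substituted) with inversion, which sets the C8 methyl centre while the oxygen stays on C4 with its configuration unchanged.

Step 7
Reactants: 9 (2R,3R)-2-[(benzyloxy)methyl]-4-[3-methoxy-4-(triisopropylsilyloxy)phenyl]-3-methylbutane-1,2-diol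
Product: 10 (2S,3R)-2-[(benzyloxy)methyl]-2-hydroxy-4-[3-methoxy-4-(triisopropylsilyloxy)phenyl]-3-methylbutanal
Conditions: (COCl)2, DMSO, CH2Cl2, −78 °C; Et3N; used crude
Reagents that add atoms: none
Why: Swern oxidation converts only the primary alcohol (the tertiary one cannot be oxidised), avoids the glycol cleavage that hypervalent iodine reagents can cause with 1,2-diols, and gives an aldehyde with no α-hydrogen.

Step 8
Reactants: 10 (2S,3R)-2-[(benzyloxy)methyl]-2-hydroxy-4-[3-methoxy-4-(triisopropylsilyloxy)phenyl]-3-methylbutanal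
Product: 11 (2RS,3S,4R)-3-[(benzyloxy)methyl]-5-[3-methoxy-4-(triisopropylsilyloxy)phenyl]-4-methylpentane-2,3-diol
Conditions: MeMgBr (3 equiv), THF, −78 to 0 °C
Reagents that add atoms: methylmagnesium bromide, C[Mg]Br
Why: Grignard addition to the aldehyde (one equivalent is spent on the tertiary OH) installs the C6 methyl group; the new carbinol centre C5 forms as a mixture of epimers that is removed by oxidation in step 11.

Step 9
Reactants: 11 (2RS,3S,4R)-3-[(benzyloxy)methyl]-5-[3-methoxy-4-(triisopropylsilyloxy)phenyl]-4-methylpentane-2,3-diol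
Product: 13 (2RS,3S,4R)-2-(benzyloxy)-3-[(benzyloxy)methyl]-3-methoxy-5-[3-methoxy-4-(triisopropylsilyloxy)phenyl]-4-methylpentane, via secondary benzyl ether 12 (not isolated)
Conditions: NaH (1.1 equiv), BnBr (1.05 equiv), Bu4NI (cat.), THF, 0 °C to rt; then NaH (3 equiv), MeI (5 equiv), 15-crown-5 (cat.), rt to 40 °C
Reagents that add atoms: benzyl bromide, BrCc1ccccc1; iodomethane, CI
Why: Two Williamson etherifications in one flask: the less hindered secondary alkoxide is benzylated first with one equivalent of benzyl bromide, then the tertiary alkoxide is methylated with excess iodomethane, benzyl (not silyl) neighbours excluding silyl migration and THF sparing the aryl TIPS ether.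

Step 10
Reactants: 13 (2RS,3S,4R)-2-(benzyloxy)-3-[(benzyloxy)methyl]-3-methoxy-5-[3-methoxy-4-(triisopropylsilyloxy)phenyl]-4-methylpentane
Product: 14 (2RS,3S,4R)-3-(hydroxymethyl)-3-methoxy-5-[3-methoxy-4-(triisopropylsilyloxy)phenyl]-4-methylpentan-2-ol
Conditions: H2 (1 atm), Pd(OH)2/C, EtOAc, rt
Reagents that add atoms: none
Why: Hydrogenolysis removes both benzyl ethers at a stage where the molecule holds no alkene, and the aryl silyl ether and the methyl ethers are inert.

Step 11
Reactants: 14 (2RS,3S,4R)-3-(hydroxymethyl)-3-methoxy-5-[3-methoxy-4-(triisopropylsilyloxy)phenyl]-4-methylpentan-2-ol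
Product: 15 (2S,3R)-2-acetyl-2-methoxy-4-[3-methoxy-4-(triisopropylsilyloxy)phenyl]-3-methylbutanal
Conditions: Dess–Martin periodinane (3 equiv), NaHCO3, CH2Cl2, 0 °C to rt; used without chromatography
Reagents that add atoms: none
Why: Dess–Martin oxidation takes the primary and the secondary alcohol to the aldehyde and the methyl ketone in one operation, merges the C5 epimers, and cannot epimerise C4 because that carbon bears no hydrogen.

Step 12
Reactants: 16 methyl bis(2,2,2-trifluoroethyl)phosphonoacetate; 17 allyl bromide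
Product: 18 methyl 2-[bis(2,2,2-trifluoroethoxy)phosphoryl]pent-4-enoate
Conditions: NaH (1.0 equiv), THF, 0 °C; 17 (1.0 equiv), rt
Reagents that add atoms: none
Why: C-Alkylation of the stabilised phosphonoacetate anion with an allylic bromide gives the α-allyl Still–Gennari reagent, the trifluoroethyl phosphonate being required because a dialkyl phosphonate would give the E enoate, which cannot cyclise.

Step 13
Reactants: 15 (2S,3R)-2-acetyl-2-methoxy-4-[3-methoxy-4-(triisopropylsilyloxy)phenyl]-3-methylbutanal; 18 methyl 2-[bis(2,2,2-trifluoroethoxy)phosphoryl]pent-4-enoate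
Product: 19 methyl (2Z,4S)-2-allyl-4-methoxy-5-oxo-4-[(2R)-1-[3-methoxy-4-(triisopropylsilyloxy)phenyl]propan-2-yl]hex-2-enoate
Conditions: 18 (1.5 equiv), KHMDS, 18-crown-6, THF, −78 °C; then 15, −78 to −40 °C
Reagents that add atoms: none
Why: Still–Gennari olefination: the weakly basic potassium phosphonate adds to the aldehyde in preference to the hindered ketone and the electron-poor phosphonate eliminates under kinetic control, which should place the ester cis to C4 (Z) in the trisubstituted alkene.

Step 14
Reactants: 19 methyl (2Z,4S)-2-allyl-4-methoxy-5-oxo-4-[(2R)-1-[3-methoxy-4-(triisopropylsilyloxy)phenyl]propan-2-yl]hex-2-enoate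
Product: 20 (4S)-6-allyl-4-methoxy-4-[(2R)-1-[3-methoxy-4-(triisopropylsilyloxy)phenyl]propan-2-yl]cyclohex-5-ene-1,3-dione
Conditions: LiHMDS (2.5 equiv), THF, −78 to 0 °C; cold 0.5 M HCl
Reagents that add atoms: none
Why: LiHMDS removes a proton from the C6 methyl group, the only enolisable position of the ketone because C4 is quaternary, and the lithium enolate adds to the C1 ester carbonyl, which the Z alkene holds on the same side of C4; loss of methoxide gives the 1,3-dione, and its deprotonation at C6 by the second equivalent of base makes the condensation irreversible. The closest known reaction type is the Dieckmann-type intramolecular Claisen condensation of 5-oxo esters to cyclohexane-1,3-diones. The ring closes in a 6-exo-trig mode (enolate carbon C6 onto the trigonal C1, whose C=O lies outside the new ring). No stereocentre is formed, and C4 and C8 carry no acidic hydrogen, so neither is at risk. The step needs deprotonation of CH3CO in preference to the bis-allylic CH2 of the allyl group, which the pKa gap of about ten units and the low temperature should secure, and it needs the Z geometry fixed in step 13; any E isomer cannot reach C1 and stays in the neutral fraction when the acidic dione is extracted into base.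

Step 15
Reactants: 20 (4S)-6-allyl-4-methoxy-4-[(2R)-1-[3-methoxy-4-(triisopropylsilyloxy)phenyl]propan-2-yl]cyclohex-5-ene-1,3-dione
Product: 21 (4S)-2-allyl-4,5-dimethoxy-4-[(2R)-1-[3-methoxy-4-(triisopropylsilyloxy)phenyl]propan-2-yl]cyclohexa-2,5-dien-1-one
Conditions: HC(OMe)3, MeOH, camphorsulfonic acid (cat.), rt
Reagents that add atoms: trimethyl orthoformate, COC(OC)OC; methanol, CO
Why: Acid-catalysed enol ether formation from a cyclic 1,3-dione is reversible, so the two regioisomers equilibrate through the ketal, and the cross-conjugated 2,5-dienone with the methoxy group on C5 is expected to be the more stable one (blocked 2,5-cyclohexadienones are favoured over their 2,4-isomers).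

Step 16
Reactants: 21 (4S)-2-allyl-4,5-dimethoxy-4-[(2R)-1-[3-methoxy-4-(triisopropylsilyloxy)phenyl]propan-2-yl]cyclohexa-2,5-dien-1-one
Product: 22 (4S)-2-allyl-4-[(2R)-1-(4-hydroxy-3-methoxyphenyl)propan-2-yl]-4,5-dimethoxycyclohexa-2,5-dien-1-one (CNP0370214.1)
Conditions: TBAF (1.1 equiv), AcOH (1.1 equiv), THF, 0 °C
Reagents that add atoms: none
Why: Fluoride cleaves the aryl silyl ether rapidly at 0 °C, and the acetic acid buffer keeps the phenoxide and the vinylogous ester out of strongly basic conditions.

**Compound list**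

1 | eugenol | C=CCc1ccc(O)c(OC)c1 | starting material
2 | 4-allyl-2-methoxy-1-(triisopropylsilyloxy)benzene | C=CCc1ccc(O[Si](C(C)C)(C(C)C)C(C)C)c(OC)c1 | intermediate
3 | methyl 2-(bromomethyl)acrylate | C=C(CBr)C(=O)OC | starting material
4 | benzyl alcohol | OCc1ccccc1 | starting material
5 | methyl 2-[(benzyloxy)methyl]prop-2-enoate | C=C(COCc1ccccc1)C(=O)OC | intermediate
6 | methyl (E)-2-[(benzyloxy)methyl]-4-[3-methoxy-4-(triisopropylsilyloxy)phenyl]but-2-enoate | COC(=O)/C(COCc1ccccc1)=C/Cc1ccc(O[Si](C(C)C)(C(C)C)C(C)C)c(OC)c1 | intermediate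
7 | (Z)-2-[(benzyloxy)methyl]-4-[3-methoxy-4-(triisopropylsilyloxy)phenyl]but-2-en-1-ol | OC/C(COCc1ccccc1)=C/Cc1ccc(O[Si](C(C)C)(C(C)C)C(C)C)c(OC)c1 | intermediate
8 | [(2R,3S)-2-[(benzyloxy)methyl]-3-[3-methoxy-4-(triisopropylsilyloxy)benzyl]oxiran-2-yl]methanol | OC[C@]1(COCc2ccccc2)O[C@H]1Cc1ccc(O[Si](C(C)C)(C(C)C)C(C)C)c(OC)c1 | intermediate
9 | (2R,3R)-2-[(benzyloxy)methyl]-4-[3-methoxy-4-(triisopropylsilyloxy)phenyl]-3-methylbutane-1,2-diol | OC[C@@](O)(COCc1ccccc1)[C@H](C)Cc1ccc(O[Si](C(C)C)(C(C)C)C(C)C)c(OC)c1 | intermediate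
10 | (2S,3R)-2-[(benzyloxy)methyl]-2-hydroxy-4-[3-methoxy-4-(triisopropylsilyloxy)phenyl]-3-methylbutanal | O=C[C@@](O)(COCc1ccccc1)[C@H](C)Cc1ccc(O[Si](C(C)C)(C(C)C)C(C)C)c(OC)c1 | intermediate
11 | (2RS,3S,4R)-3-[(benzyloxy)methyl]-5-[3-methoxy-4-(triisopropylsilyloxy)phenyl]-4-methylpentane-2,3-diol | CC(O)[C@@](O)(COCc1ccccc1)[C@H](C)Cc1ccc(O[Si](C(C)C)(C(C)C)C(C)C)c(OC)c1 | intermediate
12 | (2RS,3S,4R)-2-(benzyloxy)-3-[(benzyloxy)methyl]-5-[3-methoxy-4-(triisopropylsilyloxy)phenyl]-4-methylpentan-3-ol | CC(OCc1ccccc1)[C@@](O)(COCc1ccccc1)[C@H](C)Cc1ccc(O[Si](C(C)C)(C(C)C)C(C)C)c(OC)c1 | intermediate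
13 | (2RS,3S,4R)-2-(benzyloxy)-3-[(benzyloxy)methyl]-3-methoxy-5-[3-methoxy-4-(triisopropylsilyloxy)phenyl]-4-methylpentane | CC(OCc1ccccc1)[C@@](OC)(COCc1ccccc1)[C@H](C)Cc1ccc(O[Si](C(C)C)(C(C)C)C(C)C)c(OC)c1 | intermediate
14 | (2RS,3S,4R)-3-(hydroxymethyl)-3-methoxy-5-[3-methoxy-4-(triisopropylsilyloxy)phenyl]-4-methylpentan-2-ol | CC(O)[C@@](OC)(CO)[C@H](C)Cc1ccc(O[Si](C(C)C)(C(C)C)C(C)C)c(OC)c1 | intermediate
15 | (2S,3R)-2-acetyl-2-methoxy-4-[3-methoxy-4-(triisopropylsilyloxy)phenyl]-3-methylbutanal | CC(=O)[C@@](OC)(C=O)[C@H](C)Cc1ccc(O[Si](C(C)C)(C(C)C)C(C)C)c(OC)c1 | intermediate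
16 | methyl bis(2,2,2-trifluoroethyl)phosphonoacetate | COC(=O)CP(=O)(OCC(F)(F)F)OCC(F)(F)F | starting material
17 | allyl bromide | C=CCBr | starting material
18 | methyl 2-[bis(2,2,2-trifluoroethoxy)phosphoryl]pent-4-enoate | C=CCC(C(=O)OC)P(=O)(OCC(F)(F)F)OCC(F)(F)F | intermediate
19 | methyl (2Z,4S)-2-allyl-4-methoxy-5-oxo-4-[(2R)-1-[3-methoxy-4-(triisopropylsilyloxy)phenyl]propan-2-yl]hex-2-enoate | C=CC/C(C(=O)OC)=C/[C@@](OC)([C@H](C)Cc1ccc(O[Si](C(C)C)(C(C)C)C(C)C)c(OC)c1)C(C)=O | intermediate
20 | (4S)-6-allyl-4-methoxy-4-[(2R)-1-[3-methoxy-4-(triisopropylsilyloxy)phenyl]propan-2-yl]cyclohex-5-ene-1,3-dione | C=CCC1=C[C@@](OC)([C@H](C)Cc2ccc(O[Si](C(C)C)(C(C)C)C(C)C)c(OC)c2)C(=O)CC1=O | intermediate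
21 | (4S)-2-allyl-4,5-dimethoxy-4-[(2R)-1-[3-methoxy-4-(triisopropylsilyloxy)phenyl]propan-2-yl]cyclohexa-2,5-dien-1-one | C=CCC1=C[C@@](OC)([C@H](C)Cc2ccc(O[Si](C(C)C)(C(C)C)C(C)C)c(OC)c2)C(OC)=CC1=O | intermediate
22 | (4S)-2-allyl-4-[(2R)-1-(4-hydroxy-3-methoxyphenyl)propan-2-yl]-4,5-dimethoxycyclohexa-2,5-dien-1-one | C=CCC1=C[C@@](OC)([C@H](C)Cc2ccc(O)c(OC)c2)C(OC)=CC1=O | target

**Step count**

Total steps: 16. Longest linear sequence: 14 (steps 1, 3–11 and 13–16); steps 2 and 12 prepare the two side reagents.

**Steps most likely to fail**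

Step 14 (key step). Acyl transfer from the hindered, conjugated methyl ester to the ketone enolate may be slow, so that intermolecular condensation or base-induced isomerisation of the enoate competes with ring closure. Fallback, from 19 back to 20, with an activated acyl donor in place of the ester: hydrolysis of the methyl ester with Me3SnOH (1,2-dichloroethane, 70 °C, conditions that spare the aryl silyl ether) should give (2Z,4S)-2-allyl-4-methoxy-5-oxo-4-[(2R)-1-[3-methoxy-4-(triisopropylsilyloxy)phenyl]propan-2-yl]hex-2-enoic acid F1. 1,1′-Carbonyldiimidazole in THF should convert it into the acyl imidazolide F2. Treatment with LiHMDS (THF, −78 °C) should then bring about C-acylation of the methyl ketone enolate by the acyl imidazole, a known way to 1,3-diketones, and acidic work-up rejoins the route at 20.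

Step 15. Methanol may add faster at the less hindered C1, and the equilibrium between the two enol ethers may not lie far enough on the side of the cross-conjugated isomer, so that the linear 2,4-dienone accumulates. Fallback, from 20 back to 21, with irreversible alkylation, separation and recycling in place of equilibration: O-methylation of the vinylogous acid with trimethylsilyldiazomethane (MeOH/toluene, 0 °C) should give both enol ethers. Chromatography should separate 21 from the linear isomer (6S)-4-allyl-3,6-dimethoxy-6-[(2R)-1-[3-methoxy-4-(triisopropylsilyloxy)phenyl]propan-2-yl]cyclohexa-2,4-dien-1-one F3. F3 is hydrolysed (1 M HCl, THF, rt) back to 20 and passed through the methylation again, and the route continues from 21.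

Step 13. The non-enolisable β-keto aldehyde may fragment (loss of the formyl group or retro-aldol cleavage of the adduct) under the basic olefination conditions, or the Z selectivity may erode at the neopentylic aldehyde. Fallback, from 15 back to 19, building the alkene by two stereospecific couplings without a basic olefination: Ramirez olefination (CBr4, PPh3, Zn, CH2Cl2) should convert the aldehyde, not the hindered ketone, into (3S,4R)-3-(2,2-dibromoethenyl)-3-methoxy-5-[3-methoxy-4-(triisopropylsilyloxy)phenyl]-4-methylpentan-2-one F4. A Stille coupling with allyltributylstannane (Pd2(dba)3, tri(2-furyl)phosphine, toluene) should replace selectively the bromine trans to C4 and give (3S,4R)-3-[(1Z)-2-bromopenta-1,4-dien-1-yl]-3-methoxy-5-[3-methoxy-4-(triisopropylsilyloxy)phenyl]-4-methylpentan-2-one F5. Palladium-catalysed methoxycarbonylation of the remaining bromide, which is cis to C4 (CO, MeOH, Et3N, Pd(OAc)2/dppf, DMF, 70 °C), should then place the ester on the side of C4 with retention and rejoin the route at 19.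

**Further compounds**

F1 | step 14 | (2Z,4S)-2-allyl-4-methoxy-5-oxo-4-[(2R)-1-[3-methoxy-4-(triisopropylsilyloxy)phenyl]propan-2-yl]hex-2-enoic acid | C=CC/C(C(=O)O)=C/[C@@](OC)([C@H](C)Cc1ccc(O[Si](C(C)C)(C(C)C)C(C)C)c(OC)c1)C(C)=O
F2 | step 14 | (3S,5Z)-6-(imidazole-1-carbonyl)-3-methoxy-3-[(2R)-1-[3-methoxy-4-(triisopropylsilyloxy)phenyl]propan-2-yl]nona-5,8-dien-2-one (acyl imidazolide of F1) | C=CC/C(C(=O)n1ccnc1)=C/[C@@](OC)([C@H](C)Cc2ccc(O[Si](C(C)C)(C(C)C)C(C)C)c(OC)c2)C(C)=O
F3 | step 15 | (6S)-4-allyl-3,6-dimethoxy-6-[(2R)-1-[3-methoxy-4-(triisopropylsilyloxy)phenyl]propan-2-yl]cyclohexa-2,4-dien-1-one | C=CCC1=C[C@@](OC)([C@H](C)Cc2ccc(O[Si](C(C)C)(C(C)C)C(C)C)c(OC)c2)C(=O)C=C1OC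
F4 | step 13 | (3S,4R)-3-(2,2-dibromoethenyl)-3-methoxy-5-[3-methoxy-4-(triisopropylsilyloxy)phenyl]-4-methylpentan-2-one | BrC(Br)=C[C@@](OC)([C@H](C)Cc1ccc(O[Si](C(C)C)(C(C)C)C(C)C)c(OC)c1)C(C)=O
F5 | step 13 | (3S,4R)-3-[(1Z)-2-bromopenta-1,4-dien-1-yl]-3-methoxy-5-[3-methoxy-4-(triisopropylsilyloxy)phenyl]-4-methylpentan-2-one | C=CC/C(Br)=C/[C@@](OC)([C@H](C)Cc1ccc(O[Si](C(C)C)(C(C)C)C(C)C)c(OC)c1)C(C)=O
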